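## Retrosynthetic overview

1. The bond between carbon 2 and the aryl group is made last: enantioselective conjugate addition of 4-methoxyphenylboronic acid to a 7-hydroxy-6,8-diprenylchromone sets the only stereocentre.
2. Rings A and C of that chromone are made together: a Diels–Alder/aromatisation of a 2,4-diprenyl bis(silyloxy) diene with diethynyl ketone builds ring A, and the second ynone arm then closes ring C in the same flask.
3. The diene comes from methyl acetoacetate by γ- then α-prenylation and double O-silylation, so both prenyl positions are fixed before the arene exists.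
4. Diethynyl ketone comes from ethyl formate and ethynylmagnesium bromide; ring B is bought as the boronic acid.
5. Order of ring formation: ring A, then ring C (one operation); ring B is never constructed.

**Assumption:** the target SMILES encodes the (2S)-flavanone (at carbon 2 the priorities are ring oxygen > aryl > carbon 3 > H); "prenyl" means 3-methylbut-2-en-1-yl.

## Route

**Step 1**
Reactants: 1 methyl acetoacetate; 2 prenyl bromide (1-bromo-3-methylbut-2-ene, 2.1 equiv in two portions)
Product: 4 methyl 7-methyl-2-(3-methylbut-2-en-1-yl)-3-oxooct-6-enoate (racemic), via monoprenyl keto ester enolate 3 (not isolated)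
Conditions: NaH (1.1 equiv), THF, 0 °C; n-BuLi (1.05 equiv), 0 °C; 2 (1.0 equiv), 0 °C, 30 min; then 2 (1.1 equiv), DMPU, 0 → 45 °C
Reagents that add atoms: none
Why: The acetoacetate dianion (Huckin–Weiler) alkylates first at the more basic γ-carbon, and the remaining stabilised α-enolate is then C-alkylated by the second portion of the allylic bromide (two sequential SN2 enolate alkylations), which places both prenyl groups without regiochemical ambiguity; no target stereocentre is involved.

**Step 2**
Reactants: 4 methyl 7-methyl-2-(3-methylbut-2-en-1-yl)-3-oxooct-6-enoate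
Product: 6 (3Z)-1-methoxy-7-methyl-2-(3-methylbut-2-en-1-yl)-1,3-bis(trimethylsilyloxy)octa-1,3,6-triene, via mono-silyl enol ether 5 (not isolated)
Conditions: LiN(i-Pr)2 (1.05 equiv), THF, −78 °C; Me3SiCl (1.1 equiv), −78 → 0 °C; then LiN(i-Pr)2 (1.1 equiv), −78 °C; Me3SiCl (1.2 equiv), −78 → 0 °C; pentane, filtration under Ar, concentrate; used crude
Reagents that add atoms: chlorotrimethylsilane, C[Si](C)(C)Cl
Why: O-silylation of the β-keto ester enolate, then γ-deprotonation of the resulting vinylogous ester and a second O-silylation, is the standard two-stage preparation of Chan-type 1-alkoxy-1,3-bis(silyloxy) dienes (kinetic enolate silylation), and the hindered tetrasubstituted enol ether favours the 3Z enolate, which puts the substituent on carbon 4 on the outside of the s-cis diene.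

**Step 3**
Reactants: 7 ethyl formate; 8 ethynylmagnesium bromide (2.2 equiv)
Product: 10 penta-1,4-diyn-3-ol, via prop-2-ynal 9 (not isolated)
Conditions: THF, 0 °C → rt; then 1 M HCl, 0 °C
Reagents that add atoms: none
Why: Double Grignard addition to a formate ester gives the symmetrical secondary carbinol, because the aldehyde released from the first adduct is more electrophilic than the ester.

**Step 4**
Reactants: 10 penta-1,4-diyn-3-ol
Product: 11 penta-1,4-diyn-3-one (diethynyl ketone)
Conditions: MnO2 (activated, 10 equiv), CH2Cl2, 0 °C; filter (Celite), dry (4 Å MS); the cold solution is assayed by NMR and used at once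
Reagents that add atoms: none
Why: MnO2 oxidises the doubly propargylic alcohol selectively under neutral, non-aqueous conditions (activated-alcohol oxidation), and the volatile, polymerisation-prone ynone is never concentrated.

**Step 5**
Reactants: 6 the bis(silyloxy) diene; 11 penta-1,4-diyn-3-one (2.5 equiv)
Product: 15 7-hydroxy-6,8-bis(3-methylbut-2-en-1-yl)-4H-chromen-4-one, via Diels–Alder cycloadduct 12 (not isolated), via aryl ethynyl ketone 13 (not isolated), via diethylamino enone 14 (not isolated)
Conditions: CH2Cl2, −40 °C → rt; then Et2NH (6 equiv), EtOH, rt; then 1 M HCl, rt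
Reagents that add atoms: none
Why: Proposed new method: the electron-rich diene adds to one alkyne of the doubly activated diynone in a Diels–Alder reaction with Danishefsky-type regiochemistry (the nucleophilic terminal carbon 4 of the diene bonds to the ynone β-carbon and the acetal carbon to the α-carbon, so the acyl group ends ortho to the acetal oxygen and para to the 3-silyloxy oxygen); ethanolysis at silicon unmasks the hemiketal, which expels methanol and aromatises to the 2,4-dihydroxyaryl ethynyl ketone (ring A); diethylamine adds to the remaining ynone and the ortho-phenol displaces it on mild acidification by 6-endo addition–elimination (ring C); the closest known reactions are the cycloaddition of 1-methoxy-1,3-bis(silyloxy) dienes with acetylenic ketones and esters to give resorcinols, and the amine-mediated cyclisation of 2-hydroxyaryl ynones to chromones.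

**Step 6**
Reactants: 15 7-hydroxy-6,8-bis(3-methylbut-2-en-1-yl)-4H-chromen-4-one; 16 4-methoxyphenylboronic acid (2 equiv)
Product: 17 (2S)-7-hydroxy-2-(4-methoxyphenyl)-6,8-bis(3-methylbut-2-en-1-yl)-2,3-dihydro-4H-chromen-4-one (the target flavanone)
Conditions: Pd(OCOCF3)2 (5 mol %), (R)-t-BuPyOx [(R)-4-tert-butyl-2-(pyridin-2-yl)-4,5-dihydrooxazole, 6 mol %], NH4PF6 (30 mol %), H2O (5 equiv), ClCH2CH2Cl, 60 °C
Reagents that add atoms: none
Why: Asymmetric conjugate addition of an arylboronic acid with a cationic divalent palladium/pyridine-oxazoline catalyst: the aryl–palladium species inserts across the 2,3-double bond of the chromone on the face left open by the tert-butyl group and the palladium enolate is protonated by water, which sets carbon 2 under base-free conditions that do not open the flavanone. The (R)-ligand is specified by analogy, since the (S)-ligand is expected to give (2R)-flavanones, the same facial sense as with 3-substituted cyclohexenones. This assignment should be confirmed by CD (2S shows a positive Cotton effect near 330 nm and a negative one near 290 nm), and the ligand antipode used if the sense is reversed.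

## Compound list

1 | methyl acetoacetate (methyl 3-oxobutanoate) | CC(=O)CC(=O)OC | starting material
2 | prenyl bromide (1-bromo-3-methylbut-2-ene) | CC(C)=CCBr | starting material
3 | methyl 7-methyl-3-oxooct-6-enoate, present as its alkali-metal enolate | COC(=O)CC(=O)CCC=C(C)C | intermediate
4 | methyl 7-methyl-2-(3-methylbut-2-en-1-yl)-3-oxooct-6-enoate (racemic; the stereocentre is destroyed in step 2) | COC(=O)C(CC=C(C)C)C(=O)CCC=C(C)C | intermediate
5 | methyl 7-methyl-2-(3-methylbut-2-en-1-yl)-3-(trimethylsilyloxy)octa-2,6-dienoate (E/Z mixture) | COC(=O)C(CC=C(C)C)=C(O[Si](C)(C)C)CCC=C(C)C | intermediate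
6 | (3Z)-1-methoxy-7-methyl-2-(3-methylbut-2-en-1-yl)-1,3-bis(trimethylsilyloxy)octa-1,3,6-triene (ketene acetal geometry not defined) | COC(O[Si](C)(C)C)=C(CC=C(C)C)/C(O[Si](C)(C)C)=C/CC=C(C)C | intermediate
7 | ethyl formate | CCOC=O | starting material
8 | ethynylmagnesium bromide | C#C[Mg]Br | starting material
9 | prop-2-ynal | C#CC=O | intermediate
10 | penta-1,4-diyn-3-ol | C#CC(O)C#C | intermediate
11 | penta-1,4-diyn-3-one | C#CC(=O)C#C | intermediate
12 | 1-[6-methoxy-3,5-bis(3-methylbut-2-en-1-yl)-4,6-bis(trimethylsilyloxy)cyclohexa-1,4-dien-1-yl]prop-2-yn-1-one (diastereomer mixture; both stereocentres are lost on aromatisation) | COC1(O[Si](C)(C)C)C(CC=C(C)C)=C(O[Si](C)(C)C)C(CC=C(C)C)C=C1C(=O)C#C | intermediate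
13 | 1-[2,4-dihydroxy-3,5-bis(3-methylbut-2-en-1-yl)phenyl]prop-2-yn-1-one | C#CC(=O)c1cc(CC=C(C)C)c(O)c(CC=C(C)C)c1O | intermediate
14 | (E)-3-(diethylamino)-1-[2,4-dihydroxy-3,5-bis(3-methylbut-2-en-1-yl)phenyl]prop-2-en-1-one | CCN(CC)/C=C/C(=O)c1cc(CC=C(C)C)c(O)c(CC=C(C)C)c1O | intermediate
15 | 7-hydroxy-6,8-bis(3-methylbut-2-en-1-yl)-4H-chromen-4-one | CC(C)=CCc1cc2c(=O)ccoc2c(CC=C(C)C)c1O | intermediate
16 | 4-methoxyphenylboronic acid | COc1ccc(B(O)O)cc1 | starting material
17 | (2S)-7-hydroxy-2-(4-methoxyphenyl)-6,8-bis(3-methylbut-2-en-1-yl)-2,3-dihydro-4H-chromen-4-one (the target flavanone) | COc1ccc([C@@H]2CC(=O)c3cc(CC=C(C)C)c(O)c(CC=C(C)C)c3O2)cc1 | target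

## Summary

Total step count: 6. Longest linear sequence: 4 (steps 1, 2, 5, 6); steps 3 and 4 form a two-step side branch to the dienophile.

**Three steps most likely to fail**

Step 5 (highest risk). The hindered tetrasubstituted diene may react sluggishly, the diynone may react at both alkynes, or the amine stage may give polymer. Fallback, setting out from 6 and returning at 15: the diene 6 is combined with commercial but-3-yn-2-one, a monofunctional and stable dienophile, and worked up with ethanol and a little diethylamine to give 1-[2,4-dihydroxy-3,5-bis(3-methylbut-2-en-1-yl)phenyl]ethan-1-one F1. This is warmed with N,N-dimethylformamide dimethyl acetal in toluene to give (E)-3-(dimethylamino)-1-[2,4-dihydroxy-3,5-bis(3-methylbut-2-en-1-yl)phenyl]prop-2-en-1-one F2, and aqueous HCl closes F2 to chromone 15 with loss of dimethylamine. Rings A and C are then made in two operations, but the prenyl regiochemistry is still set by the diene.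

Step 6. The free phenol flanked by two prenyl groups could undergo Wacker-type or acid-promoted cyclisation at divalent palladium, and the electron-rich chromone is a weak acceptor. Fallback, setting out from 15 and returning at 17: 15 is silylated with t-BuMe2SiOTf and 2,6-lutidine to give 7-(tert-butyldimethylsilyloxy)-6,8-bis(3-methylbut-2-en-1-yl)-4H-chromen-4-one F3. F3 is arylated with 16 under the Pd(OCOCF3)2/(R)-t-BuPyOx conditions, now with no free phenol and a less deactivated enone, to give (2S)-7-(tert-butyldimethylsilyloxy)-2-(4-methoxyphenyl)-6,8-bis(3-methylbut-2-en-1-yl)-2,3-dihydro-4H-chromen-4-one F4. The silyl ether is then removed with KHF2 in MeOH at rt, near-neutral conditions that do not open or racemise the flavanone, to give 17.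

Step 4. Penta-1,4-diyn-3-one is volatile, lachrymatory and prone to polymerise, so the oxidation/filtration may give a low or unreliable titre. Fallback, setting out from 8 and returning at 15: ethynylmagnesium bromide 8 is added to commercial 3-(trimethylsilyl)prop-2-ynal to give 1-(trimethylsilyl)penta-1,4-diyn-3-ol F5, which MnO2 oxidises to the heavier and more stable 1-(trimethylsilyl)penta-1,4-diyn-3-one F6. F6 is used in place of 11 under the step 5 conditions: the diene 6 adds at the unsubstituted ethynyl ketone terminus, the silyl cap is removed during the diethylamine/ethanol stage, and amine addition and acid ring closure give chromone 15.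

## Further compounds

F1 | step 5 | 1-[2,4-dihydroxy-3,5-bis(3-methylbut-2-en-1-yl)phenyl]ethan-1-one | CC(=O)c1cc(CC=C(C)C)c(O)c(CC=C(C)C)c1O
F2 | step 5 | (E)-3-(dimethylamino)-1-[2,4-dihydroxy-3,5-bis(3-methylbut-2-en-1-yl)phenyl]prop-2-en-1-one | CN(C)/C=C/C(=O)c1cc(CC=C(C)C)c(O)c(CC=C(C)C)c1O
F3 | step 6 | 7-(tert-butyldimethylsilyloxy)-6,8-bis(3-methylbut-2-en-1-yl)-4H-chromen-4-one | CC(C)=CCc1cc2c(=O)ccoc2c(CC=C(C)C)c1O[Si](C)(C)C(C)(C)C
F4 | step 6 | (2S)-7-(tert-butyldimethylsilyloxy)-2-(4-methoxyphenyl)-6,8-bis(3-methylbut-2-en-1-yl)-2,3-dihydro-4H-chromen-4-one | COc1ccc([C@@H]2CC(=O)c3cc(CC=C(C)C)c(O[Si](C)(C)C(C)(C)C)c(CC=C(C)C)c3O2)cc1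
F5 | step 4 | 1-(trimethylsilyl)penta-1,4-diyn-3-ol | C#CC(O)C#C[Si](C)(C)C
F6 | step 4 | 1-(trimethylsilyl)penta-1,4-diyn-3-one | C#CC(=O)C#C[Si](C)(C)C
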